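The constants split one stream. Free catalyst turns starting material into open intermediate, second catalyst binds that reversibly and hands it to the reagent as product, and capture agent turns open intermediate into trapped intermediate.

    starting material + free catalyst → free catalyst + open intermediate (k1 = 0.0648 M⁻¹ s⁻¹)
    second catalyst + open intermediate ⇌ catalyst intermediate (K2 = 3.68 M⁻¹, k2 = 8.85 M⁻¹ s⁻¹)
    reagent + catalyst intermediate → second catalyst + product (k3 = 0.0636 M⁻¹ s⁻¹)
    open intermediate + capture agent → trapped intermediate (k4 = 0.00158 M⁻¹ s⁻¹)

| flask | starting material | reagent | capture agent | free catalyst | second catalyst | time | remark |
|---|---|---|---|---|---|---|---|
| summer | 1.9 M | 1.99 M | 0.570 M | 95 mM | 19 mM | 6.0 min | a closed flask charged with all of it at once and left for 6.0 min |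
| winter | 1.9 M | 1.99 M | 0.570 M | 95 mM | 19 mM |  | one stirred flow tank at steady state, fed with the mixture as stated, mean residence time 6.0 min |
| spring | 1.9 M | 1.99 M | 0.570 M | 95 mM | 19 mM |  | a single well-mixed tank run continuously and read at steady state, 30.0 min in it on average |
| dusk | 1.9 M | 1.99 M | 0.570 M | 95 mM | 19 mM | 6.0 min | plug flow through a tube for 6.0 min, no back-mixing |

- the set-up with the highest share of product in all that became product or trapped intermediate, at the outlet or at the end ("none" if the first two lie within 2 percentage points) (summer / winter / spring / dusk / none)
- share of product in all that became product or trapped intermediate, at the outlet or at the end, summer
- share of product in all that became product or trapped intermediate, at the outlet or at the end, winter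
- share of product in all that became product or trapped intermediate, at the outlet or at the end, spring
- share of product in all that became product or trapped intermediate, at the outlet or at the end, dusk

- the stated concentrations are those of everything mixed, before any reaction; amounts are the same in each set-up
- run time (summer): 6.0 min

The base odds are 9.83: the product made per trapped intermediate made, with everything as charged and open intermediate tending to nil. This is a selectivity factor. While binding stands in balance, the odds at any moment are these, scaled by reagent over capture agent and by second catalyst, each as a fraction of its charge, and divided by one plus the binding constant times the open intermediate. A tank's outlet share is odds over one plus odds.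

A hand reckoning reaches winter, with reagent and capture agent held as charged. The first step converts 68.9% of the charge. Round one counts all of it as open intermediate, giving odds of 1.69 and a share of 62.8%. Put back, full turnover of 45.6% of the charge, times the bound part, gives product 37.7% and trapped intermediate 22.3%. That leaves open intermediate 8.83%, less than the 68.9% that round one counted. Round two takes the middle, 38.9%, giving odds of 2.64 and a share of 72.5%.

The forecast says 72% for summer, 75% for winter, 79% for spring and 72% for dusk, with spring best, because “whichever set-up holds that intermediate lowest and longest favours product”. Its winter stands above the hand reckoning.

The simulation gives 71.9%, 74.7%, 79.3% and 71.9% in that order, and spring is best, ahead of winter by 4.6 percentage points.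

In dusk at the asked time, binding relaxes with a half-life of 0.0638 s, against 12 min for reagent by the turnover step. Catalyst intermediate stands at 77.1% of the second catalyst charged, and, each step taken net, it forms at 0.998 times the rate at which the reagent turns it into product. With the dusk readings of open intermediate 50.1%, reagent 74% and capture agent 64%, the odds are 2.51, a momentary share of 71.5%.

In the neighbour like dusk with 0.0047 M of second catalyst, the base odds scale to 2.43. Its readings of 68.4%, 92% and 58% give odds of 0.670, a momentary share of 40.1%. The computed share there, counted over the whole run, is 38.7%.

The constants used here belong to no real substance; no experiment stands behind them.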